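Late in a flask target can be lost as well as made, so I read the runs for that loss before I reckoned any yield.

all flasks: free catalyst 70 mM

| charge | substrate | reagent | temperature | remark | time |
|---|---|---|---|---|---|
| spring | 0.20 M | 1.4 M | 10 °C | run made earlier |  |
| midnight | 0.88 M | 1.4 M | 25 °C | run made earlier |  |
| ash | 1.4 M | 1.40 M | 25 °C |  | 20 h |
| alder | 0.40 M | 1.40 M | 25 °C |  | 20 h |
| oak | 0.50 M | 1.40 M | 25 °C |  | 20 h |
| cedar | 0.80 M | 1.40 M | 25 °C |  | 20 h |

- the flasks put in order of amount of target, in percent of the substrate charged, best first, at 20 h (ash / alder / oak / cedar)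
- the same order at 6.0 d (ash / alder / oak / cedar)
- the amount of target, in percent of the substrate charged of the flask you put first, at 20 h
- the amount of target, in percent of the substrate charged of the flask you put last, at 20 h

| run | time / h | target / % | substrate / % |
|---|---|---|---|
| spring | 4.00 | 0.1 | 99.5 |
| spring | 10.0 | 2.3 | 97.0 |
| spring | 20.0 | 6.9 | 90.7 |
| spring | 30.0 | 13.1 | 83.9 |
| spring | 40.0 | 19.2 | 77.4 |
| midnight | 2.00 | 1.2 | 98.4 |
| midnight | 5.00 | 4.8 | 94.4 |
| midnight | 10.0 | 9.0 | 88.4 |
| midnight | 15.0 | 13.7 | 82.2 |
| midnight | 20.0 | 18.0 | 77.3 |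

(scatter of a reading: 0.3 percentage points)



The flasks differed in [substrate] and stood at the temperature of the midnight run, so I leaned on that run. Its target line looked nearly straight, but its columns did not add up: at 20.0 h, target 18.0 % and substrate 77.3 % left a gap of 4.70 % of the charge. At 5.00 h that gap had read 0.800 %, so it seemed to grow with the target already formed. I therefore defined the loss constant of target, a pseudo-first-order constant, as the gap divided by the area under the target line, taken as a triangle. That reading, which carried the scatter, gave 0.0261 h⁻¹.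

Here I looked for the crossing: I expected making to fall as a charge ran down while loss went on with the target present, so I compared how long the charges lasted. Midnight used substrate at 9.99 mM h⁻¹. At that pace I reckoned alder's charge to last 40.0 h, less than cedar's 80.1 h, so I expected alder to lose its lead by 6.0 d.

The forecast gave alder > oak > cedar > ash at 20 h, with 39 % and 11.2 %. It kept alder > oak > cedar > ash at 6.0 d, judging that “dilute flasks probably stay slightly ahead”, and there my reckoning differed.

The flasks gave alder > oak > cedar > ash at 20 h, with 26.8 % and 12.5 %, and cedar > oak > alder > ash at 6.0 d.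

    reagent + free catalyst → catalyst intermediate A (k = 0.00400 M⁻¹ min⁻¹, Ea = 72.0 kJ mol⁻¹)
    catalyst intermediate C → free catalyst + target (k = 0.0300 min⁻¹, Ea = 80.0 kJ mol⁻¹)
    catalyst intermediate A → catalyst intermediate B (k = 0.0260 min⁻¹, Ea = 83.0 kJ mol⁻¹)
    substrate + catalyst intermediate B ⇌ catalyst intermediate C (K = 0.450 M⁻¹, k = 0.0700 M⁻¹ min⁻¹, Ea = 63.0 kJ mol⁻¹, ΔH = −32.0 kJ mol⁻¹)
    reagent + target → over-reaction product (k = 2.90 × 10⁻⁴ M⁻¹ min⁻¹, Ea = 91.0 kJ mol⁻¹)
    target + free catalyst ⇌ isomer of the product + free catalyst, rate k6*[free catalyst]*[target] forward; the back reaction follows from the equilibrium constant (K = 13.0, k = 0.00340 M⁻¹ min⁻¹, Ea = 64.0 kJ mol⁻¹, ΔH = −33.0 kJ mol⁻¹)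
    (constants at 25 °C)

In alder at 20.0 h, the loss constant reckoned 7.00 % lost, and isomer of the product plus over-reaction product stood at 7.32 %. The neighbour was alder with 0.35 M of reagent, and it held 13.3 % target at 20.0 h. The same reckoning gave 3.47 % lost, but the two products stood at 1.87 %. Its over-reaction product was 0.611 %, less than alder's 5.92 %.

(The earlier runs and the new flask come from a simulation with constants of no real substance, noise included.)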